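## Structural features

The target is a (2S)-flavanone in which a benzene ring A is fused to a dihydropyranone ring C (O1, C2, C3, C4=O) and a 3,5-dihydroxyphenyl ring B sits on C2. Ring A is fully substituted: hydroxyls on C5 and C7, 3-methylbut-2-enyl (prenyl) groups on C6 and C8, the ring oxygen on C8a and the C4 carbonyl on C4a. C2 is the only stereocentre, so no stereocentres stand next to each other; it is benzylic, bonded to O1 and β to the ketone, and can therefore be erased by E1cB opening of ring C to the 2′-hydroxychalcone. The fragile groups are the two trisubstituted alkenes, each ortho to phenolic oxygen: protic and Lewis acids close them onto the phenols as dimethylchromans, HX adds to them, hydrogenolysis and electrophilic oxidants are excluded, and the electron-rich polyphenol also oxidises in base under air. The real difficulty is twofold: placing two C-prenyl groups at defined positions of a phloroglucinol nucleus, where direct electrophilic prenylation gives mixtures, and making C2 as one enantiomer and keeping it through deprotection. The key step exploits the local symmetry of ring A: C6–C7–C8 with its two prenyl groups and O7 is the pattern of a symmetrical ketone whose α-carbons already carry the prenyl CH2 groups, and C5–C4a–C8a is a malonyl unit, so ring A closes by forming C5–C6 and C8–C8a. The ring A made this way is symmetrical, so the oxygens that become O1 and the 5-OH are equivalent until the C4 carbonyl distinguishes them.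

## Logic of the disconnections

18 ⇒ 17. The four phenolic O–H bonds are exchanged for O–CH2 acetal bonds. The phenols must be masked through the hydroxide and amine-base steps, and a single global removal at the end is the shortest arrangement. Nothing is gained in skeleton, but all earlier chemistry becomes base-tolerant. The demand is a final cleavage that spares two acid-sensitive alkenes and C2.

17 ⇒ 16. The O1–C2 bond is cut. It is the one bond to the stereocentre that a catalytic asymmetric heteroatom conjugate addition can form, and cutting it opens ring C and removes the only stereocentre together. The precursor 16 is achiral. The forward step needs exactly one free ortho hydroxyl, catalyst control of the face of the β-carbon, and kinetic control, because the closure is reversible under base.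

16 ⇒ 13 + 15, and 15 ⇒ 14. The C2=C3 enone bond is cut as an aldol condensation, which divides the molecule into 13 and 15. Compound 15 cannot enolise, so the crossed condensation is unambiguous. The protecting groups must survive hydroxide, which is why acetals are used; 15 comes from 14 by cutting two O–C acetal bonds.

13 ⇒ 12 ⇒ 11. One acetal is restored, then the C4–C4a bond is cut as the acylation of an aryl anion. Electrophilic acylation is avoided because its Lewis or Brønsted acids would cyclise the ortho-prenyl phenols. In 11 the last ring hydrogen lies between two acetal oxygens, the ideal site for directed lithiation. The forward steps need ring metalation to beat deprotonation of the benzylic/allylic CH2 groups, and need the carbonyl, once in place, to single out one of the two equivalent ortho acetals for removal.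

11 ⇒ 10. Three O–C acetal bonds are cut to reveal 10. The forward step needs O- rather than C-alkylation of an ambident phloroglucinol.

10 ⇒ 6 + 7 (key disconnection). The bonds C5–C6 and C8–C8a (flavanone numbering) are cut, that is, the two bonds from the prenyl-bearing ring carbons to the flanking oxygenated carbons. Both prenyl groups are then placed by the constitution of a ketone and not by aromatic substitution. A pentasubstituted benzene becomes a symmetrical open-chain ketone derivative plus a three-carbon diacid chloride. A check of the atom mapping shows that 5 and 7 supply all six ring carbons and all three oxygens of 10 with nothing left over. The forward step needs both acylations to occur at carbon, so the enol oxygen must stay blocked until the ring is closed, and the acid set free must not attack the alkenes.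

6 ⇒ 5 ⇒ 4 ⇒ 1 + 2 (by way of 3). The O–Si bond is cut, then two ester groups are added back on the α-carbons, then the two bonds between those α-carbons and the allylic CH2 groups are cut one after the other. The ester groups make the α,α′-dialkylation mild and regioselective and are removed in one neutral operation. This reaches commercial 1 and two equivalents of commercial 2. The second alkylation, which acts on 3, must go to the other α-carbon and not to the same one.

## Other disconnections considered

Alternative 1: The cut goes through O1–C8a and C4–C4a, removing ring C and leaving a ring A aryne and a chiral three-carbon chain. In the forward step CsF would release the aryne from 3,5-bis(benzyloxy)-2-(trimethylsilyl)phenyl trifluoromethanesulfonate A2. The alkoxide of methyl (3S)-3-[3,5-bis(methoxymethoxy)phenyl]-3-hydroxypropanoate A3 would add at C8a, the C5 benzyloxy group placing the charge at C4a. The aryl anion would then attack the ester to close ring C as the chromanone A1.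
- In favour: the stereocentre comes from a well-established asymmetric reduction or aldol reaction and no bond to it is made or broken in the annulation. On security of C2 this alternative is better than the chosen plan, whose ring closure is reversible. It is equally convergent.
- Against: A1 carries no prenyl groups. They would have to be put on C6 and C8 of a finished flavanone, which is the poorly selective electrophilic prenylation the chosen plan avoids, and under base it exposes C2 to ring opening. The benzyl ethers cannot be removed by hydrogenolysis once prenyl groups are present.
- Mechanism: the aryl anion can be quenched by the acidic α-CH2 of the ester, and the β-aryl alkoxide can undergo retro-aldol cleavage.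
- Step economy: A2 needs several steps, and the late prenylation adds more of low efficiency. The plan is expected to be longer and weaker on the central structural problem.

Alternative 2: The cut is C4a–C5, so ring A is folded from a polycarbonyl chain attached to a preformed chiral dihydropyranone. In the forward step Mg(OMe)2 would form the dienolate of the dihydropyranone-tethered diketo ester A5, C4a would attack the ester carbon, and loss of methoxide and enolisation would give the 5,7-diol A4.
- In favour: the prenyl groups are placed by enolate alkylation, as in the chosen plan, so the two are equal on regiocontrol. Ring A needs no protecting groups, and only the ring B acetals remain after the annulation. On the number of steps after the ring-forming event this alternative is better.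
- Mechanism: both plans close ring A by a Claisen-type C-acylation that is pulled forward by aromatisation and threatened by O-acylation, so they are equal in kind.
- Against: A5 is a tricarbonyl chain with two stereorandom α-prenyl centres on a base-sensitive vinylogous ester. Its assembly needs several C–C bond formations on β-keto ester intermediates. The C2–O1 bond lies β to the C4 carbonyl, so the base of the key step can open the heterocycle by E1cB and erase C2 before ring A forms. In the chosen plan C2 does not exist during the annulation.
- Step economy: the effort moves from the end of the route to the precursor, so the total is expected to be similar or higher.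

Alternative 3: The cut is C8a–C8 and C6–C7, a benzannulation of a four-carbon and a two-carbon unit. In the forward step, heating 2-prenyl-3-(triisopropylsilyloxy)cyclobutenone A7 with the prenyl siloxyalkyne A8 would open the cyclobutenone to a vinylketene. That adds to the alkyne, and ring opening, six-electron electrocyclisation and tautomerisation would give the phenol A6.
- In favour: the regiochemistry is dictated by the pericyclic sequence. The conditions are neutral and thermal, which is better for the prenyl groups than an annulation that sets HCl free. A6 has one free hydroxyl and two silylated ones, so the two ortho oxygens are already differentiated. The chosen plan must create that by protection and selective unmasking, so here the alternative is better.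
- Against: A7 and A8 each need their own multi-step preparation, so the two prenyl groups are introduced in two separate sequences and not in one double alkylation. 3-Siloxycyclobutenones are less established partners than 3-alkyl or 3-alkoxy ones. The acyl group at C4a still has to be attached without Lewis acid.
- Step economy: the route to the ring A stage is expected to be clearly longer than the four steps to 10, partly repaid by one or two fewer steps afterwards.

Key step: step 4

Assumption: the quinidine-derived amine–thiourea named in step 10 is taken to give the 2S product by analogy with this catalyst class; if the sense proves opposite, the pseudoenantiomeric quinine-derived catalyst is used.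

Remark on design: the enol ether carries a triisopropylsilyl group in place of the more usual trimethylsilyl group, because the smaller group is lost after the first acylation and open-chain cases then lactonise. The acetyl group is introduced by directed metalation and not by Friedel–Crafts acetylation of 10, because the acids of the latter would cyclise the prenyl groups.

## Route

Step 1
Reactants: 1 dimethyl 3-oxopentanedioate; 2 1-bromo-3-methylbut-2-ene (two equivalents in all)
Product: 4 dimethyl 2,4-bis(3-methylbut-2-enyl)-3-oxopentanedioate, via monoprenyl keto diester 3 (not isolated)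
Conditions: NaH (1.05 equiv), THF, 0 °C, then 2 (1.0 equiv); then NaH (1.05 equiv) and 2 (1.05 equiv), 0 °C → rt
Reagents that add atoms: 1-bromo-3-methylbut-2-ene (second equivalent), CC(C)=CCBr
Why: Double C-alkylation of a β-keto diester enolate, run as two deprotonation–alkylation cycles in one flask; in monoalkylated 3 the untouched CH2 is the more acidic and less hindered site, so the second prenyl group should enter at the other α-carbon and not geminally. Compound 4 is expected as a mixture of diastereomers and enol forms, whose stereocentres disappear in step 2 and need no control.

Step 2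
Reactants: 4 dimethyl 2,4-bis(3-methylbut-2-enyl)-3-oxopentanedioate
Product: 5 2,10-dimethylundeca-2,9-dien-6-one
Conditions: LiCl, H2O, DMSO, 150 °C
Reagents that add atoms: none
Why: Krapcho dealkoxycarbonylation: chloride demethylates each ester by SN2 and the β-keto carboxylates lose CO2 under neutral conditions. This avoids the retro-Claisen cleavage that threatens basic hydrolysis and the hot acid that would endanger the alkenes.

Step 3
Reactants: 5 2,10-dimethylundeca-2,9-dien-6-one
Product: 6 [(2,10-dimethylundeca-2,5,9-trien-6-yl)oxy]tri(propan-2-yl)silane (E/Z mixture)
Conditions: i-Pr3SiOTf, Et3N, CH2Cl2, 0 °C → rt; pentane extraction without aqueous acid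
Reagents that add atoms: tri(propan-2-yl)silyl trifluoromethanesulfonate, CC(C)[Si](OS(=O)(=O)C(F)(F)F)(C(C)C)C(C)C
Why: Soft enolisation and O-silylation of a ketone; the ketone is symmetrical, so only one constitutional enol ether can form. Its double-bond geometry is irrelevant because both α-carbons end up in the aromatic ring.

Step 4
Reactants: 6 [(2,10-dimethylundeca-2,5,9-trien-6-yl)oxy]tri(propan-2-yl)silane; 7 malonyl dichloride (propanedioyl dichloride)
Product: 10 2,4-bis(3-methylbut-2-enyl)benzene-1,3,5-triol, via silyl enol ether keto acid chloride 8 (not isolated), via aryl silyl ether 9 (not isolated)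
Conditions: 7 (1.05 equiv), Et2O (0.05 M), −78 → −20 °C; cold aq. NaHCO3 wash; then Bu4NF, AcOH, THF, 0 °C, argon
Reagents that add atoms: none
Why: Effenberger [3+3] annulation: the enol ether carbon of 6 attacks one acid chloride of 7 (C8–C8a in flavanone numbering), and the silyloxocarbenium ion formed should lose a proton and not silicon, because chloride attack at the hindered triisopropylsilyl centre is slow, so the oxygen stays blocked in 8. The HCl set free equilibrates the enol ether isomers by C-protonation, and the isomer with its double bond toward the second α-carbon closes ring A by a 6-(enolendo)-exo-trig C-acylation on the remaining acid chloride (C5–C6). Proton loss and enolisation aromatise the ring to 9, and buffered fluoride frees 10. The closest known reaction type is the annulation of ketone enol ethers with malonyl dichloride, which gives cyclic 1,3,5-triones when the enol oxygen stays substituted and 4-hydroxy-2-pyranones when it is freed. No stereocentre is formed. The selectivity needed is C- over O-acylation in the ring closure, and the bulky silyl group secures it by denying the oxygen to the acid chloride; unlike an O-alkyl group it can still be removed from the aromatised product without acid. The positions of the two prenyl groups are fixed by the symmetry of 5, and ether at low temperature is chosen so that HCl does not add to the alkenes.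

Step 5
Reactants: 10 2,4-bis(3-methylbut-2-enyl)benzene-1,3,5-triol
Product: 11 1,3,5-tris(methoxymethoxy)-2,4-bis(3-methylbut-2-enyl)benzene
Conditions: MeOCH2Cl, i-Pr2NEt, CH2Cl2, 0 °C → rt
Reagents that add atoms: chloromethyl methyl ether, COCCl
Why: O-alkylation of phenols (acetal ether formation) with a hard alkoxymethyl chloride and an amine base, which favours O- over C-alkylation of the phloroglucinol. The three acetals make the ring base-stable and turn the two oxygens flanking the last ring C–H into directing groups.

Step 6
Reactants: 11 1,3,5-tris(methoxymethoxy)-2,4-bis(3-methylbut-2-enyl)benzene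
Product: 12 1-[2,4,6-tris(methoxymethoxy)-3,5-bis(3-methylbut-2-enyl)phenyl]ethanone
Conditions: n-BuLi, THF, 0 °C; then MeC(O)N(OMe)Me, −78 → 0 °C; aq. NH4Cl
Reagents that add atoms: N-methoxy-N-methylacetamide, CC(=O)N(C)OC
Why: Directed ortho-metalation followed by Weinreb ketone synthesis: the only ring C–H lies between two acetal oxygens, whose joint coordination should steer n-BuLi there in preference to the benzylic/allylic CH2 groups. The aryllithium is acylated through a chelated tetrahedral intermediate, so the ketone forms without any acid that would cyclise the ortho-prenyl units.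

Step 7
Reactants: 12 1-[2,4,6-tris(methoxymethoxy)-3,5-bis(3-methylbut-2-enyl)phenyl]ethanone
Product: 13 1-[2-hydroxy-4,6-bis(methoxymethoxy)-3,5-bis(3-methylbut-2-enyl)phenyl]ethanone
Conditions: MgBr2·OEt2 (1.1 equiv), Et2O/CH2Cl2, −20 → 0 °C; aq. NH4Cl
Reagents that add atoms: none
Why: Chelation-controlled acetal cleavage: MgBr2 binds the carbonyl oxygen and one flanking acetal oxygen, and bromide removes that methoxymethyl group. The magnesium phenoxide chelate then occupies the carbonyl, so the second ortho acetal and the para acetal, which lack this activation, should remain.

Step 8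
Reactants: 14 3,5-dihydroxybenzaldehyde
Product: 15 3,5-bis(methoxymethoxy)benzaldehyde
Conditions: MeOCH2Cl, i-Pr2NEt, CH2Cl2, 0 °C → rt
Reagents that add atoms: chloromethyl methyl ether, COCCl
Why: O-alkylation of phenols (acetal ether formation); the acetals are chosen because they survive the hydroxide of step 9 and leave in the same final operation as those on ring A.

Step 9
Reactants: 13 1-[2-hydroxy-4,6-bis(methoxymethoxy)-3,5-bis(3-methylbut-2-enyl)phenyl]ethanone; 15 3,5-bis(methoxymethoxy)benzaldehyde
Product: 16 (E)-1-[2-hydroxy-4,6-bis(methoxymethoxy)-3,5-bis(3-methylbut-2-enyl)phenyl]-3-[3,5-bis(methoxymethoxy)phenyl]prop-2-en-1-one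
Conditions: KOH, EtOH/H2O, 0 °C → rt; cold AcOH to pH 6
Reagents that add atoms: none
Why: Claisen–Schmidt condensation: the methyl ketone enolate adds to the non-enolisable aldehyde and E1cB dehydration gives the E-enone. In strong hydroxide the product rests as the chalcone phenoxide, so closure to racemic flavanone should not intervene before the cold, mild acidification.

Step 10
Reactants: 16 (E)-1-[2-hydroxy-4,6-bis(methoxymethoxy)-3,5-bis(3-methylbut-2-enyl)phenyl]-3-[3,5-bis(methoxymethoxy)phenyl]prop-2-en-1-one
Product: 17 (2S)-2-[3,5-bis(methoxymethoxy)phenyl]-5,7-bis(methoxymethoxy)-6,8-bis(3-methylbut-2-enyl)-2,3-dihydrochromen-4-one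
Conditions: 1-[3,5-bis(trifluoromethyl)phenyl]-3-[(9R)-6′-methoxycinchonan-9-yl]thiourea (10 mol %), toluene, 0 °C → rt, stopped before equilibration
Reagents that add atoms: none
Why: Organocatalytic intramolecular oxa-Michael addition (6-endo-trig): the quinuclidine nitrogen deprotonates the 2′-hydroxyl while the thiourea hydrogen-bonds the enone carbonyl, and the chiral ion pair should deliver the phenoxide oxygen to the Si face of the β-carbon, which sets C2 as S. The reaction is run under kinetic control because the closure is reversible under base, and the product should be enriched further by crystallisation.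

Step 11
Reactants: 17 (2S)-2-[3,5-bis(methoxymethoxy)phenyl]-5,7-bis(methoxymethoxy)-6,8-bis(3-methylbut-2-enyl)-2,3-dihydrochromen-4-one
Product: 18 (2S)-2-(3,5-dihydroxyphenyl)-5,7-dihydroxy-6,8-bis(3-methylbut-2-enyl)-2,3-dihydrochromen-4-one
Conditions: HCl (ca. 1.5 M), MeOH, 0 °C → rt, argon; NaHCO3 quench
Reagents that add atoms: none
Why: Acid-catalysed acetal methanolysis frees the four phenols. Dilute acid, low temperature and short contact are chosen because aryl acetals should cleave faster than the prenyl groups cyclise onto the neighbouring phenols, and acid-mediated opening of ring C at C2 is slow under these conditions.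

## Compound list

1 | dimethyl 3-oxopentanedioate | COC(=O)CC(=O)CC(=O)OC | starting material
2 | 1-bromo-3-methylbut-2-ene | CC(C)=CCBr | starting material
3 | dimethyl 2-(3-methylbut-2-enyl)-3-oxopentanedioate | COC(=O)CC(=O)C(CC=C(C)C)C(=O)OC | intermediate (not isolated)
4 | dimethyl 2,4-bis(3-methylbut-2-enyl)-3-oxopentanedioate | COC(=O)C(CC=C(C)C)C(=O)C(CC=C(C)C)C(=O)OC | intermediate
5 | 2,10-dimethylundeca-2,9-dien-6-one | CC(C)=CCCC(=O)CCC=C(C)C | intermediate
6 | [(2,10-dimethylundeca-2,5,9-trien-6-yl)oxy]tri(propan-2-yl)silane | CC(C)=CCCC(O[Si](C(C)C)(C(C)C)C(C)C)=CCC=C(C)C | intermediate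
7 | malonyl dichloride (propanedioyl dichloride) | O=C(Cl)CC(=O)Cl | starting material
8 | 9-methyl-4-(3-methylbut-2-enyl)-3-oxo-5-[tri(propan-2-yl)silyloxy]deca-5,8-dienoyl chloride | O=C(Cl)CC(=O)C(CC=C(C)C)C(O[Si](C(C)C)(C(C)C)C(C)C)=CCC=C(C)C | intermediate (not isolated)
9 | 4,6-bis(3-methylbut-2-enyl)-5-[tri(propan-2-yl)silyloxy]benzene-1,3-diol | CC(C)=CCc1c(O)cc(O)c(CC=C(C)C)c1O[Si](C(C)C)(C(C)C)C(C)C | intermediate (not isolated)
10 | 2,4-bis(3-methylbut-2-enyl)benzene-1,3,5-triol | CC(C)=CCc1c(O)cc(O)c(CC=C(C)C)c1O | intermediate
11 | 1,3,5-tris(methoxymethoxy)-2,4-bis(3-methylbut-2-enyl)benzene | COCOc1cc(OCOC)c(CC=C(C)C)c(OCOC)c1CC=C(C)C | intermediate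
12 | 1-[2,4,6-tris(methoxymethoxy)-3,5-bis(3-methylbut-2-enyl)phenyl]ethanone | CC(=O)c1c(OCOC)c(CC=C(C)C)c(OCOC)c(CC=C(C)C)c1OCOC | intermediate
13 | 1-[2-hydroxy-4,6-bis(methoxymethoxy)-3,5-bis(3-methylbut-2-enyl)phenyl]ethanone | CC(=O)c1c(O)c(CC=C(C)C)c(OCOC)c(CC=C(C)C)c1OCOC | intermediate
14 | 3,5-dihydroxybenzaldehyde | O=Cc1cc(O)cc(O)c1 | starting material
15 | 3,5-bis(methoxymethoxy)benzaldehyde | COCOc1cc(C=O)cc(OCOC)c1 | intermediate
16 | (E)-1-[2-hydroxy-4,6-bis(methoxymethoxy)-3,5-bis(3-methylbut-2-enyl)phenyl]-3-[3,5-bis(methoxymethoxy)phenyl]prop-2-en-1-one | O=C(/C=C/c1cc(OCOC)cc(OCOC)c1)c1c(O)c(CC=C(C)C)c(OCOC)c(CC=C(C)C)c1OCOC | intermediate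
17 | (2S)-2-[3,5-bis(methoxymethoxy)phenyl]-5,7-bis(methoxymethoxy)-6,8-bis(3-methylbut-2-enyl)-2,3-dihydrochromen-4-one | CC(C)=CCc1c(OCOC)c(CC=C(C)C)c2c(c1OCOC)C(=O)C[C@@H](c1cc(OCOC)cc(OCOC)c1)O2 | intermediate
18 | (2S)-2-(3,5-dihydroxyphenyl)-5,7-dihydroxy-6,8-bis(3-methylbut-2-enyl)-2,3-dihydrochromen-4-one | CC(C)=CCc1c(O)c(CC=C(C)C)c2c(c1O)C(=O)C[C@@H](c1cc(O)cc(O)c1)O2 | target

## Step count and least certain steps

Total step count: 11. Longest linear sequence: 10 steps (steps 1–7 and 9–11); step 8 is a one-step side branch.

Step 4 (key step). The most likely failure is premature loss of the silyl group after the first acylation, which frees the β-diketone and diverts the ring closure to O-acylation (lactonisation). Two further risks are Markovnikov addition of HCl to the prenyl alkenes and intermolecular double acylation if the second acylation is slow. The fallback gives up the annulation and places the prenyl groups by two cycles of directed ortho-metalation and alkylation. It sets out from 2 and purchased benzene-1,3,5-triol F1. F1 is converted with MeOCH2Cl and NaH in DMF into 1,3,5-tris(methoxymethoxy)benzene F2. Lithiation of F2 with n-BuLi in THF at 0 °C, transmetalation with CuI and alkylation with 2 should give 1,3,5-tris(methoxymethoxy)-2-(3-methylbut-2-enyl)benzene F3. A second identical cycle can only metalate one of the two equivalent positions between acetal oxygens, and should give 11, where the route is rejoined.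

Step 10. The risk is poor facial selectivity, because the internal hydrogen bond of the 2′-hydroxyl to the carbonyl competes with catalyst binding and the neighbouring prenyl group crowds the nucleophilic oxygen. A second risk is erosion of enantiomeric purity by reversible ring opening under the basic catalyst. The fallback closes the ring without stereocontrol and resolves kinetically by asymmetric transfer hydrogenation. It sets out from 16: NaOAc in refluxing EtOH should give racemic 2-[3,5-bis(methoxymethoxy)phenyl]-5,7-bis(methoxymethoxy)-6,8-bis(3-methylbut-2-enyl)-2,3-dihydrochromen-4-one F4. RuCl(p-cymene)[(R,R)-TsDPEN] with HCO2H/Et3N is then expected to reduce the 2R ketone faster, to the cis alcohol (2R,4R)-2-[3,5-bis(methoxymethoxy)phenyl]-5,7-bis(methoxymethoxy)-6,8-bis(3-methylbut-2-enyl)-3,4-dihydro-2H-chromen-4-ol F5, leaving 17, which is separated and taken into step 11. At most half of the material is recovered this way.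

Step 7. The risk is over-cleavage, with loss of both ortho acetals once excess Lewis acid is present, or sluggish cleavage at the hindered, prenyl-flanked position. The fallback removes all three acetals and re-protects selectively. It sets out from 12: brief HCl in MeOH at 0 °C should give 1-[2,4,6-trihydroxy-3,5-bis(3-methylbut-2-enyl)phenyl]ethanone F6. MeOCH2Cl (2.2 equiv) and i-Pr2NEt then leave the carbonyl-bonded hydroxyl free, because it is the least nucleophilic, and give 13.

Step 6. The risk is competing proton transfer: lateral metalation at the benzylic/allylic CH2 groups in place of ring metalation, or enolisation of the acetamide by the hindered aryllithium in place of addition. The fallback makes the aryl anion by halogen–lithium exchange, which is faster than any deprotonation at −78 °C. It sets out from 11: NBS in MeCN at −20 °C should give 2-bromo-1,3,5-tris(methoxymethoxy)-4,6-bis(3-methylbut-2-enyl)benzene F7. Exchange with t-BuLi (2 equiv) in THF at −78 °C and inverse addition to Ac2O then gives 12.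

Step 11. The risk is acid-catalysed addition of the freed ortho phenols across the prenyl alkenes, hydrochlorination, and slow acid-induced opening of ring C. The fallback exchanges the acetals for silyl ethers under buffered, non-protic conditions and hydrolyses those at neutral pH. It sets out from 17: Me3SiOTf and 2,2′-bipyridyl in MeCN at 0 °C should give (2S)-2-[3,5-bis(trimethylsilyloxy)phenyl]-6,8-bis(3-methylbut-2-enyl)-5,7-bis(trimethylsilyloxy)-2,3-dihydrochromen-4-one F8. Neutral water at rt then hydrolyses F8 to 18.

## Further compounds

F1 | step 4 | benzene-1,3,5-triol (purchased) | Oc1cc(O)cc(O)c1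
F2 | step 4 | 1,3,5-tris(methoxymethoxy)benzene | COCOc1cc(OCOC)cc(OCOC)c1
F3 | step 4 | 1,3,5-tris(methoxymethoxy)-2-(3-methylbut-2-enyl)benzene | COCOc1cc(OCOC)c(CC=C(C)C)c(OCOC)c1
F4 | step 10 | racemic 2-[3,5-bis(methoxymethoxy)phenyl]-5,7-bis(methoxymethoxy)-6,8-bis(3-methylbut-2-enyl)-2,3-dihydrochromen-4-one | CC(C)=CCc1c(OCOC)c(CC=C(C)C)c2c(c1OCOC)C(=O)CC(c1cc(OCOC)cc(OCOC)c1)O2
F5 | step 10 | (2R,4R)-2-[3,5-bis(methoxymethoxy)phenyl]-5,7-bis(methoxymethoxy)-6,8-bis(3-methylbut-2-enyl)-3,4-dihydro-2H-chromen-4-ol | CC(C)=CCc1c(OCOC)c(CC=C(C)C)c2c(c1OCOC)[C@H](O)C[C@H](c1cc(OCOC)cc(OCOC)c1)O2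
F6 | step 7 | 1-[2,4,6-trihydroxy-3,5-bis(3-methylbut-2-enyl)phenyl]ethanone | CC(=O)c1c(O)c(CC=C(C)C)c(O)c(CC=C(C)C)c1O
F7 | step 6 | 2-bromo-1,3,5-tris(methoxymethoxy)-4,6-bis(3-methylbut-2-enyl)benzene | COCOc1c(Br)c(OCOC)c(CC=C(C)C)c(OCOC)c1CC=C(C)C
F8 | step 11 | (2S)-2-[3,5-bis(trimethylsilyloxy)phenyl]-6,8-bis(3-methylbut-2-enyl)-5,7-bis(trimethylsilyloxy)-2,3-dihydrochromen-4-one | CC(C)=CCc1c(O[Si](C)(C)C)c(CC=C(C)C)c2c(c1O[Si](C)(C)C)C(=O)C[C@@H](c1cc(O[Si](C)(C)C)cc(O[Si](C)(C)C)c1)O2
A1 | alternative 1 | (2S)-5,7-bis(benzyloxy)-2-[3,5-bis(methoxymethoxy)phenyl]-2,3-dihydrochromen-4-one | O=C1C[C@@H](c2cc(OCOC)cc(OCOC)c2)Oc2cc(OCc3ccccc3)cc(OCc3ccccc3)c21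
A2 | alternative 1 | 3,5-bis(benzyloxy)-2-(trimethylsilyl)phenyl trifluoromethanesulfonate | C[Si](C)(C)c1c(OS(=O)(=O)C(F)(F)F)cc(OCc2ccccc2)cc1OCc1ccccc1
A3 | alternative 1 | methyl (3S)-3-[3,5-bis(methoxymethoxy)phenyl]-3-hydroxypropanoate | COC(=O)C[C@H](O)c1cc(OCOC)cc(OCOC)c1
A4 | alternative 2 | (2S)-2-[3,5-bis(methoxymethoxy)phenyl]-5,7-dihydroxy-6,8-bis(3-methylbut-2-enyl)-2,3-dihydrochromen-4-one | CC(C)=CCc1c(O)c(CC=C(C)C)c2c(c1O)C(=O)C[C@@H](c1cc(OCOC)cc(OCOC)c1)O2
A5 | alternative 2 | methyl 4-[(2S)-2-[3,5-bis(methoxymethoxy)phenyl]-4-oxo-2,3-dihydropyran-6-yl]-7-methyl-2-(3-methylbut-2-enyl)-3-oxooct-6-enoate | COC(=O)C(CC=C(C)C)C(=O)C(CC=C(C)C)C1=CC(=O)C[C@@H](c2cc(OCOC)cc(OCOC)c2)O1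
A6 | alternative 3 | 2,4-bis(3-methylbut-2-enyl)-3,5-bis[tri(propan-2-yl)silyloxy]phenol | Oc1cc(O[Si](C(C)C)(C(C)C)C(C)C)c(CC=C(C)C)c(O[Si](C(C)C)(C(C)C)C(C)C)c1CC=C(C)C
A7 | alternative 3 | 2-(3-methylbut-2-enyl)-3-[tri(propan-2-yl)silyloxy]cyclobut-2-en-1-one | O=C1CC(O[Si](C(C)C)(C(C)C)C(C)C)=C1CC=C(C)C
A8 | alternative 3 | [(5-methylhex-4-en-1-yn-1-yl)oxy]tri(propan-2-yl)silane | CC(C)=CCC#CO[Si](C(C)C)(C(C)C)C(C)C
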